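## The problem

Target **21** is a benzoic acid with a methoxy group at C4 and two allylic side chains at C3 and C5. An arene with the oxygen and carboxyl substituents in place can be bought, so no ring has to be made and the task is the construction of the two chains. Both chains begin identically as ArCH2–CH=C(CH3)–C–O with an E-trisubstituted alkene (C1''–C4'' in the short arm, C1'–C4' in the long arm). The short arm ends at the primary alcohol C4''; the long arm continues from the carbinol C4' into a linear prenyl unit C5'H2–C6'H=C7'(CH3)2. The only stereocentre, (R)-C4', is remote from every other element of the structure, so it must be set by a reagent, and once formed it is an allylic alcohol that would ionise in strong acid. The benzylic methylenes C1' and C1'' are also allylic, so base can move the alkenes into conjugation with the ring or expel the allylic oxygen by 1,4-elimination; both E geometries must therefore be set stereospecifically and not equilibrated afterwards. The carboxyl group needs a mask that withstands organometallic reagents and comes off without strong acid. The enabling feature is that C4' is an allylic carbinol carbon bearing CH2–CH=C(CH3)2: cutting C4'–C5' and tying the C4' oxygen to C7' turns the long arm into the 2-methylbut-3-en-2-yl ether of the same hydroxyprenyl unit as the short arm, so both arms can come from one symmetric precursor.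

## Retrosynthesis

**Carboxyl unmasking, 21 from 19 through 20.** Only the C–O bonds of a bicyclic orthoester are cut: in **19** the acid is carried as a 4-methyl-2,6,7-trioxabicyclo[2.2.2]octan-1-yl (OBO) group. An ester would be attacked by alkyllithium, a carboxylate salt would be insoluble and invite ortho-metalation, and an amide would need harsh hydrolysis. The orthoester has no carbonyl group, ignores strong base, and opens in dilute aqueous acid to the triol monoester **20**, which hydroxide cleaves. **19** is not simpler in skeleton, but it can survive the key step. The forward step must use acid weak enough to leave the C4' allylic alcohol alone.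

**Key disconnection, 19 from 16.** The C4'–C5' bond is cut and the C4' oxygen is joined to C7', giving the bis-allylic ether **16**. **16** has no stereocentre and its two arms differ only in the substituent on oxygen. Adding a prenyl metal to an enal would give the branched 1,1-dimethylallyl isomer by allylic transposition, and cutting C3'–C4' would need a separately made trisubstituted alkenyl metal on one arm only. The [2,3]-sigmatropic shift gives the linear prenyl group by its topology and creates C4' in the same event. The forward reaction must remove a proton at C4' only, take its enantiocontrol from a chiral ligand on lithium, and run cold enough to stay on the concerted path.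

**Ether bond, 16 from 15, and 15 from 12 and 13.** The bond between the ether oxygen and C4' is cut to the primary allylic bromide **12** and the tertiary alcohol **13**, used as its potassium salt **14**. The reverse polarity (primary alkoxide, tertiary electrophile) cannot be a clean substitution. The other arm must not carry a free hydroxyl here, because a primary alkoxide would outrun **14** and oligomerise with the bromide; hence the silyl ether **15**. The silyl group is removed (to **16**) just before the key step, where the free hydroxyl is wanted as its alkoxide. The forward substitution has to beat elimination toward the arene.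

**Desymmetrisation, 12 from 11 from 10.** The C–Br bond goes back to the alcohol **11**, and **11** to the bis-silyl ether **10** by adding one silyl group. **10** has a mirror plane and equivalent arms, so cleavage of either silyl ether gives the same **11**. The forward step is statistical and relies on recycling recovered **10** and the over-deprotected diol.

**Carboxyl masking, 10 from 9, 9 from 7 and 8, 7 from 6.** The orthoester **10** is an isomer of the oxetanyl ester **9**, which is the ester of acid **7** with the oxetane alcohol **8**; **7** comes from the methyl ester **6**. The mask is placed after the organoaluminium chemistry, whose Lewis acidity an orthoester would not tolerate, and before the strongly basic steps. The Lewis-acid isomerisation must spare two primary allylic silyl ethers.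

**Both arms at once, 6 from 3 and 4 through 5.** The two benzyl–alkenyl bonds C1'–C2' and C1''–C2'' are cut together to the bis(benzylic bromide) **3** and two equivalents of the alkenylalane **5**, made from the silyl propargyl ether **4** by methyl–aluminium addition across the triple bond. Allylating the arene with a C5 allylic electrophile would raise linear/branched and E/Z questions, and allylic oxidation of two prenyl groups would give alcohol/aldehyde mixtures twice. This cut fixes the E geometry in the syn carbometalation and uses the symmetry fully. The precursors are a one-ring C11 ester and a three-carbon alkyne. The coupling must occur at both sites with retention of geometry and leave the ester alone.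

**Arene, 3 from 2 from 1.** The two C–Br bonds go back to the methyl groups of **2**, which comes from the acid **1** by methylation of both oxygens. **1** has all four ring substituents in their final positions, so no aromatic substitution and no regiochemical question arises.

## Roads not taken

**Alternative 1:** The benzene ring is cut at C2–C3 and C5–C6. The acyclic ketone **A1** supplies C3, C4 and C5 (its carbonyl becomes C4, its two α-methylenes C3 and C5), and the ester-bearing vinamidinium salt **A2** supplies C2, C1 and C6. Base-mediated double condensation closes the ring as the phenol **A3**; O-methylation, desilylation and saponification follow. Its merits are that the 1,3,4,5-substitution pattern cannot come out wrong and that the route is convergent. It is also gentler than the chosen plan in one respect: strong base meets the molecule only when the ring is a phenoxide, which lowers the acidity of C1' and C1''. Its weak points are that **A1** is a long unsymmetrical chain that must already contain the finished (R)-C4' centre and both E alkenes. The annulation therefore solves neither the stereocentre nor the geometry; it moves both into a linear synthesis with no symmetry to exploit, and it builds an arene that can be bought. The hindered phenol of **A3** must also be methylated between two ortho substituents. Against its milder base profile the chosen plan sets the two-for-one installation of the arms, a stereocentre created in the same step as its C–C bond, and a shorter sequence.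

**Alternative 2:** The cut is C3'–C4'. The carbamate **A4** is lithiated next to oxygen by an alkyllithium–chiral diamine base and captured by the alkenyl boronate **A5**. The alkenyl group then migrates from boron to carbon with loss of the carbamate, giving the secondary allylic boronate **A6**, which is oxidised to the alcohol with retention. Its merit is stereocontrol: asymmetric lithiation of primary carbamates is more predictable than a ligand-mediated rearrangement of a bis-allylic ether, so on enantioselectivity this road is the stronger one. It also never requires selective deprotonation of the arene fragment. Its weak points are structural. **A5** needs a boron-bearing trisubstituted alkene on one arm only, so the arms must be attached one at a time and the symmetric double coupling is lost. The methyl ester of **A5** must survive a lithiated carbamate. **A6** is an allylic boronate prone to 1,3-boron shift and must be oxidised at once. The diamine antipode needed for (R)-C4' may be the less accessible one. Against its better enantiocontrol the chosen plan sets symmetry, a shorter route from cheaper fragments, and a fallback that secures the stereocentre by reagent-controlled allylboration.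

**Alternative 3:** The ring is cut at C3–C4 and C5–C6. The 3-alkylcoumalate **A7** and the 1-methoxyalkyne **A8** combine in an inverse-demand [4+2] cycloaddition, and loss of the bridging carboxyl unit as gas gives the arene **A9**. Its merits are convergence and a regiochemistry that follows from polarity: the nucleophilic alkyne carbon bearing the chain bonds to C6 of the pyrone, placing the methoxy carbon next to the pyrone's alkyl group. On paper it is the most convergent of the four plans. Its weak points are that both partners need multistep syntheses, that **A8** is a sensitive ynol ether that must already carry the (R)-C4' centre made by some other asymmetric step, that the 3-substituent slows the cycloaddition, and that the heating needed for cycloaddition and extrusion acts on skipped aryl–allyl and allylic silyl ether units. As in Alternative 1, the key step makes a benzene ring that is available commercially. Against its convergence the chosen plan sets a key step that addresses the one real difficulty of the target, the C4' carbinol with its linear prenyl group.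

Key step: step 11

Assumption: the bis(oxazoline) enantiomer is chosen to deliver the (R)-carbinol.

Abbreviations: TBS = tert-butyldimethylsilyl; OBO = 4-methyl-2,6,7-trioxabicyclo[2.2.2]octan-1-yl.

## Route

Step 1
Reactants: 1 4-hydroxy-3,5-dimethylbenzoic acid
Product: 2 methyl 4-methoxy-3,5-dimethylbenzoate
Conditions: MeI (3 equiv), K2CO3 (3 equiv), DMF, rt → 40 °C
Reagents that add atoms: iodomethane, CI
Why: Carboxylate alkylation and Williamson etherification of the phenoxide in one operation; the 2,6-dimethylphenoxide is hindered but methylates readily with iodomethane in DMF.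

Step 2
Reactants: 2 methyl 4-methoxy-3,5-dimethylbenzoate
Product: 3 methyl 3,5-bis(bromomethyl)-4-methoxybenzoate
Conditions: NBS (2.1 equiv), AIBN (cat.), PhCF3, 85 °C
Reagents that add atoms: N-bromosuccinimide, O=C1CCC(=O)N1Br
Why: Wohl–Ziegler benzylic bromination, once on each methyl group; the ester deactivates the ring toward electrophilic bromination.

Step 3
Reactants: 3 methyl 3,5-bis(bromomethyl)-4-methoxybenzoate; 4 tert-butyldimethyl(prop-2-yn-1-yloxy)silane
Product: 6 methyl 3,5-bis[(E)-4-(tert-butyldimethylsilyloxy)-3-methylbut-2-en-1-yl]-4-methoxybenzoate, via alkenyldimethylalane 5 (not isolated)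
Conditions: 4 (2.6 equiv), AlMe3, Cp2ZrCl2 (0.25 equiv), CH2Cl2, 0 °C → rt; excess AlMe3 removed in vacuo; then 3, Pd(PPh3)4 (5 mol %), THF, rt
Reagents that add atoms: trimethylaluminium, C[Al](C)C
Why: Negishi zirconium-catalysed carboalumination adds methyl and aluminium syn across the alkyne with aluminium on the terminal carbon, and the palladium-catalysed alkenylalane–benzyl halide coupling transfers the alkenyl group with retention, so both arm alkenes form E in one operation; removing excess AlMe3 first protects the ester.

Step 4
Reactants: 6 methyl 3,5-bis[(E)-4-(tert-butyldimethylsilyloxy)-3-methylbut-2-en-1-yl]-4-methoxybenzoate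
Product: 7 3,5-bis[(E)-4-(tert-butyldimethylsilyloxy)-3-methylbut-2-en-1-yl]-4-methoxybenzoic acid
Conditions: LiOH·H2O, THF–MeOH–H2O, rt → 40 °C; then 1 M HCl to pH 4–5, 0 °C
Reagents that add atoms: lithium hydroxide, [Li+].[OH-]
Why: Ester saponification; primary TBS ethers tolerate aqueous hydroxide and a brief, cold, mildly acidic work-up.

Step 5
Reactants: 7 3,5-bis[(E)-4-(tert-butyldimethylsilyloxy)-3-methylbut-2-en-1-yl]-4-methoxybenzoic acid; 8 (3-methyloxetan-3-yl)methanol
Product: 9 (3-methyloxetan-3-yl)methyl 3,5-bis[(E)-4-(tert-butyldimethylsilyloxy)-3-methylbut-2-en-1-yl]-4-methoxybenzoate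
Conditions: DCC (1.2 equiv), DMAP (0.1 equiv), CH2Cl2, 0 °C → rt
Reagents that add atoms: none
Why: Steglich esterification under neutral conditions that leave the oxetane and the silyl ethers untouched.

Step 6
Reactants: 9 (3-methyloxetan-3-yl)methyl 3,5-bis[(E)-4-(tert-butyldimethylsilyloxy)-3-methylbut-2-en-1-yl]-4-methoxybenzoate
Product: 10 1-{3,5-bis[(E)-4-(tert-butyldimethylsilyloxy)-3-methylbut-2-en-1-yl]-4-methoxyphenyl}-4-methyl-2,6,7-trioxabicyclo[2.2.2]octane
Conditions: BF3·OEt2 (0.25 equiv), CH2Cl2, −15 → 0 °C; Et3N quench; Et3N-deactivated silica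
Reagents that add atoms: none
Why: Lewis-acid-catalysed rearrangement of an oxetanyl ester to the bicyclic OBO orthoester: the ester carbonyl opens the activated oxetane to a 1,3-dioxan-2-ylium ion, which the released alkoxide closes; a catalytic charge at low temperature should spare the primary allylic TBS ethers.

Step 7
Reactants: 10 1-{3,5-bis[(E)-4-(tert-butyldimethylsilyloxy)-3-methylbut-2-en-1-yl]-4-methoxyphenyl}-4-methyl-2,6,7-trioxabicyclo[2.2.2]octane
Product: 11 (E)-4-{3-[(E)-4-(tert-butyldimethylsilyloxy)-3-methylbut-2-en-1-yl]-2-methoxy-5-(4-methyl-2,6,7-trioxabicyclo[2.2.2]octan-1-yl)phenyl}-2-methylbut-2-en-1-ol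
Conditions: TBAF (1.0 equiv), THF, 0 °C, stopped at partial conversion; recovered 10 and diol recycled
Reagents that add atoms: none
Why: Fluoride-mediated desilylation run to partial conversion; the two silyl ethers are equivalent by symmetry, so a single mono-alcohol forms, and the orthoester is inert to the basic fluoride.

Step 8
Reactants: 11 (E)-4-{3-[(E)-4-(tert-butyldimethylsilyloxy)-3-methylbut-2-en-1-yl]-2-methoxy-5-(4-methyl-2,6,7-trioxabicyclo[2.2.2]octan-1-yl)phenyl}-2-methylbut-2-en-1-ol
Product: 12 1-{3-[(E)-4-bromo-3-methylbut-2-en-1-yl]-5-[(E)-4-(tert-butyldimethylsilyloxy)-3-methylbut-2-en-1-yl]-4-methoxyphenyl}-4-methyl-2,6,7-trioxabicyclo[2.2.2]octane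
Conditions: CBr4 (1.2 equiv), PPh3 (1.2 equiv), 2,6-lutidine (0.5 equiv), CH2Cl2, −20 → 0 °C
Reagents that add atoms: tetrabromomethane, BrC(Br)(Br)Br
Why: Appel bromination; bromide displaces the alkoxyphosphonium at the primary carbon by SN2 without allylic transposition, and the amine buffer protects the orthoester from adventitious HBr.

Step 9
Reactants: 12 1-{3-[(E)-4-bromo-3-methylbut-2-en-1-yl]-5-[(E)-4-(tert-butyldimethylsilyloxy)-3-methylbut-2-en-1-yl]-4-methoxyphenyl}-4-methyl-2,6,7-trioxabicyclo[2.2.2]octane; 13 2-methylbut-3-en-2-ol
Product: 15 1-{3-[(E)-4-(tert-butyldimethylsilyloxy)-3-methylbut-2-en-1-yl]-4-methoxy-5-[(E)-3-methyl-4-(2-methylbut-3-en-2-yloxy)but-2-en-1-yl]phenyl}-4-methyl-2,6,7-trioxabicyclo[2.2.2]octane, via potassium 2-methylbut-3-en-2-olate 14 (not isolated)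
Conditions: 13 (5 equiv), KH (3 equiv), THF, 0 °C; then 12, 0 °C → rt
Reagents that add atoms: none
Why: Williamson ether synthesis of a tertiary alkoxide with an unhindered primary allylic bromide, a combination well known for 1,1-dimethylallyl ethers; excess free alcohol tempers the basicity, and the silyl ether keeps the other arm from competing as a nucleophile.

Step 10
Reactants: 15 1-{3-[(E)-4-(tert-butyldimethylsilyloxy)-3-methylbut-2-en-1-yl]-4-methoxy-5-[(E)-3-methyl-4-(2-methylbut-3-en-2-yloxy)but-2-en-1-yl]phenyl}-4-methyl-2,6,7-trioxabicyclo[2.2.2]octane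
Product: 16 (E)-4-{2-methoxy-3-[(E)-3-methyl-4-(2-methylbut-3-en-2-yloxy)but-2-en-1-yl]-5-(4-methyl-2,6,7-trioxabicyclo[2.2.2]octan-1-yl)phenyl}-2-methylbut-2-en-1-ol
Conditions: TBAF (1.5 equiv), THF, 0 °C → rt
Reagents that add atoms: none
Why: Fluoride-mediated desilylation; the bis-allylic ether and the orthoester are inert to fluoride.

Step 11
Reactants: 16 (E)-4-{2-methoxy-3-[(E)-3-methyl-4-(2-methylbut-3-en-2-yloxy)but-2-en-1-yl]-5-(4-methyl-2,6,7-trioxabicyclo[2.2.2]octan-1-yl)phenyl}-2-methylbut-2-en-1-ol
Product: 19 (2E,4R)-1-{3-[(E)-4-hydroxy-3-methylbut-2-en-1-yl]-2-methoxy-5-(4-methyl-2,6,7-trioxabicyclo[2.2.2]octan-1-yl)phenyl}-3,7-dimethylocta-2,6-dien-4-ol, via lithium alkoxide 17 (not isolated), via C4'-lithiated ether 18 (not isolated)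
Conditions: n-BuLi (1.0 equiv), Et2O, −78 °C; then added to premixed t-BuLi (2.5 equiv) and C2-symmetric 2,2'-(pentane-3,3-diyl)bis(4-isopropyl-4,5-dihydrooxazole) (2.5 equiv; the antipode that gives (R)-19), hexane, −78 °C; H2O quench at −78 °C
Reagents that add atoms: none
Why: n-BuLi first turns the C4'' hydroxyl into the lithium alkoxide 17, whose charge protects the adjacent C4''H2 from a second deprotonation; the t-BuLi–bis(oxazoline) complex then removes a proton from C4', the only CH2 next to the ether oxygen (the tertiary carbon on the other side has none), to give the ligand-bound α-oxyallyllithium 18. 18 rearranges by a concerted suprafacial [2,3]-sigmatropic shift through a five-membered envelope transition state in which C4' bonds to the terminal vinyl carbon (the future C5'), the O–C(CH3)2 bond breaks and the C6'=C7' alkene forms, so the prenyl group is linear by the topology of the shift and no ring is closed. The closest known reaction type is the enantioselective [2,3]-Wittig rearrangement of allyl ethers promoted by t-BuLi and a chiral bis(oxazoline). The C4' stereocentre is controlled by the chiral ligand on lithium, either through the choice between the two enantiotopic C4' protons or through the face on which the ligand-bound, configurationally mobile allyllithium meets the vinyl group, with inversion at the lithium-bearing carbon. The step needs site selectivity for C4'–H over the benzylic–allylic C1'–H and C1''–H; the E geometry holds C1' trans to the ether oxygen, so a base bound at that oxygen reaches only C4'–H, and the hexane-rich medium at −78 °C disfavours undirected deprotonation. It also needs the [2,3] path to win over the [1,2] and [1,4] shifts, which the low temperature and the unhindered vinyl terminus secure, and the C2'=C3' geometry to be kept, which holds as long as 18 rearranges before its allyl unit can rotate. The new C6'=C7' alkene has two methyl groups on C7' and raises no geometry question.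

Step 12
Reactants: 19 (2E,4R)-1-{3-[(E)-4-hydroxy-3-methylbut-2-en-1-yl]-2-methoxy-5-(4-methyl-2,6,7-trioxabicyclo[2.2.2]octan-1-yl)phenyl}-3,7-dimethylocta-2,6-dien-4-ol
Product: 21 3-[(E)-4-hydroxy-3-methylbut-2-en-1-yl]-5-[(2E,4R)-4-hydroxy-3,7-dimethylocta-2,6-dien-1-yl]-4-methoxybenzoic acid, via triol monoester 20 (not isolated)
Conditions: PPTS (0.2 equiv), THF–H2O, rt; then LiOH·H2O (5 equiv), rt; then 1 M HCl to pH 3–4, 0 °C
Reagents that add atoms: water, O; lithium hydroxide, [Li+].[OH-]
Why: Mild aqueous acid hydrolyses the orthoester only as far as the monoester 20 of the triol, and hydroxide then saponifies that ester; neither stage is harsh enough to ionise the C4' allylic alcohol, so the stereocentre and both E alkenes are untouched.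

## Compound list

1 | 4-hydroxy-3,5-dimethylbenzoic acid | Cc1cc(C(=O)O)cc(C)c1O | starting material
2 | methyl 4-methoxy-3,5-dimethylbenzoate | COC(=O)c1cc(C)c(OC)c(C)c1 | intermediate
3 | methyl 3,5-bis(bromomethyl)-4-methoxybenzoate | COC(=O)c1cc(CBr)c(OC)c(CBr)c1 | intermediate
4 | tert-butyldimethyl(prop-2-yn-1-yloxy)silane | C#CCO[Si](C)(C)C(C)(C)C | starting material
5 | [(E)-3-(tert-butyldimethylsilyloxy)-2-methylprop-1-en-1-yl]dimethylalane | C[Al](C)/C=C(\C)CO[Si](C)(C)C(C)(C)C | intermediate
6 | methyl 3,5-bis[(E)-4-(tert-butyldimethylsilyloxy)-3-methylbut-2-en-1-yl]-4-methoxybenzoate | COC(=O)c1cc(C/C=C(\C)CO[Si](C)(C)C(C)(C)C)c(OC)c(C/C=C(\C)CO[Si](C)(C)C(C)(C)C)c1 | intermediate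
7 | 3,5-bis[(E)-4-(tert-butyldimethylsilyloxy)-3-methylbut-2-en-1-yl]-4-methoxybenzoic acid | OC(=O)c1cc(C/C=C(\C)CO[Si](C)(C)C(C)(C)C)c(OC)c(C/C=C(\C)CO[Si](C)(C)C(C)(C)C)c1 | intermediate
8 | (3-methyloxetan-3-yl)methanol | CC1(CO)COC1 | starting material
9 | (3-methyloxetan-3-yl)methyl 3,5-bis[(E)-4-(tert-butyldimethylsilyloxy)-3-methylbut-2-en-1-yl]-4-methoxybenzoate | CC1(COC(=O)c2cc(C/C=C(\C)CO[Si](C)(C)C(C)(C)C)c(OC)c(C/C=C(\C)CO[Si](C)(C)C(C)(C)C)c2)COC1 | intermediate
10 | 1-{3,5-bis[(E)-4-(tert-butyldimethylsilyloxy)-3-methylbut-2-en-1-yl]-4-methoxyphenyl}-4-methyl-2,6,7-trioxabicyclo[2.2.2]octane | CC12COC(c3cc(C/C=C(\C)CO[Si](C)(C)C(C)(C)C)c(OC)c(C/C=C(\C)CO[Si](C)(C)C(C)(C)C)c3)(OC1)OC2 | intermediate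
11 | (E)-4-{3-[(E)-4-(tert-butyldimethylsilyloxy)-3-methylbut-2-en-1-yl]-2-methoxy-5-(4-methyl-2,6,7-trioxabicyclo[2.2.2]octan-1-yl)phenyl}-2-methylbut-2-en-1-ol | CC12COC(c3cc(C/C=C(\C)CO)c(OC)c(C/C=C(\C)CO[Si](C)(C)C(C)(C)C)c3)(OC1)OC2 | intermediate
12 | 1-{3-[(E)-4-bromo-3-methylbut-2-en-1-yl]-5-[(E)-4-(tert-butyldimethylsilyloxy)-3-methylbut-2-en-1-yl]-4-methoxyphenyl}-4-methyl-2,6,7-trioxabicyclo[2.2.2]octane | CC12COC(c3cc(C/C=C(\C)CBr)c(OC)c(C/C=C(\C)CO[Si](C)(C)C(C)(C)C)c3)(OC1)OC2 | intermediate
13 | 2-methylbut-3-en-2-ol | CC(C)(O)C=C | starting material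
14 | potassium 2-methylbut-3-en-2-olate | CC(C)([O-])C=C.[K+] | intermediate
15 | 1-{3-[(E)-4-(tert-butyldimethylsilyloxy)-3-methylbut-2-en-1-yl]-4-methoxy-5-[(E)-3-methyl-4-(2-methylbut-3-en-2-yloxy)but-2-en-1-yl]phenyl}-4-methyl-2,6,7-trioxabicyclo[2.2.2]octane | CC12COC(c3cc(C/C=C(\C)COC(C)(C)C=C)c(OC)c(C/C=C(\C)CO[Si](C)(C)C(C)(C)C)c3)(OC1)OC2 | intermediate
16 | (E)-4-{2-methoxy-3-[(E)-3-methyl-4-(2-methylbut-3-en-2-yloxy)but-2-en-1-yl]-5-(4-methyl-2,6,7-trioxabicyclo[2.2.2]octan-1-yl)phenyl}-2-methylbut-2-en-1-ol | CC12COC(c3cc(C/C=C(\C)CO)c(OC)c(C/C=C(\C)COC(C)(C)C=C)c3)(OC1)OC2 | intermediate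
17 | lithium alkoxide of 16 (lithium on the C4'' oxygen) | CC12COC(c3cc(C/C=C(\C)CO[Li])c(OC)c(C/C=C(\C)COC(C)(C)C=C)c3)(OC1)OC2 | intermediate
18 | C4'-lithio derivative of 17 (lithium on the ether α-carbon, configuration set by the ligand) | CC12COC(c3cc(C/C=C(\C)CO[Li])c(OC)c(C/C=C(\C)C([Li])OC(C)(C)C=C)c3)(OC1)OC2 | intermediate
19 | (2E,4R)-1-{3-[(E)-4-hydroxy-3-methylbut-2-en-1-yl]-2-methoxy-5-(4-methyl-2,6,7-trioxabicyclo[2.2.2]octan-1-yl)phenyl}-3,7-dimethylocta-2,6-dien-4-ol | CC12COC(c3cc(C/C=C(\C)CO)c(OC)c(C/C=C(\C)[C@H](O)CC=C(C)C)c3)(OC1)OC2 | intermediate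
20 | 3-hydroxy-2-(hydroxymethyl)-2-methylpropyl 3-[(E)-4-hydroxy-3-methylbut-2-en-1-yl]-5-[(2E,4R)-4-hydroxy-3,7-dimethylocta-2,6-dien-1-yl]-4-methoxybenzoate | CC(CO)(CO)COC(=O)c1cc(C/C=C(\C)CO)c(OC)c(C/C=C(\C)[C@H](O)CC=C(C)C)c1 | intermediate
21 | 3-[(E)-4-hydroxy-3-methylbut-2-en-1-yl]-5-[(2E,4R)-4-hydroxy-3,7-dimethylocta-2,6-dien-1-yl]-4-methoxybenzoic acid (CNP0122795.1) | COc1c(C/C=C(\C)CO)cc(C(=O)O)cc1C/C=C(\C)[C@H](O)CC=C(C)C | target

## Step count and risk

Total: 12 steps. Longest linear sequence: 12 steps (1 to 21); compounds 4, 8 and 13 are purchased.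

**Step 11 (key step).** Two things are most likely to go wrong. The first is proton removal at the doubly activated benzylic–allylic C1' or C1'' position instead of C4', followed by 1,4-elimination of the tertiary alkoxide or migration of the alkene into conjugation with the ring. The second is erosion of enantioselectivity: the lithium alkoxide of the spectator arm can enter mixed aggregates with the chiral lithium complex, and the precedent is strongest for benzyl and propargyl ethers, not for an allyl-stabilised carbanion. Lithiation ortho to the orthoester and the [1,2]-shift are lesser risks at −78 °C. Fallback: the carbanion is given up and C4' is made from an aldehyde. Setting out from 11, oxidation with MnO2 gives the enal (E)-4-{3-[(E)-4-(tert-butyldimethylsilyloxy)-3-methylbut-2-en-1-yl]-2-methoxy-5-(OBO)phenyl}-2-methylbut-2-enal F1. Asymmetric allylboration with the antipode of B-allyldiisopinocampheylborane that leads to the (R)-carbinol (expected to be the one derived from (−)-α-pinene) gives the homoallylic alcohol F2. Cross-metathesis of its terminal vinyl group with 2-methylbut-2-ene under the second-generation Grubbs catalyst gives the prenyl compound F3, the mono-TBS ether of 19. TBAF then brings the route back at 19.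

**Step 9.** The tertiary alkoxide may act as a base on the acidic C1'–H and cause 1,4-elimination of HBr toward an aryl diene, or attack in the SN2' sense and transpose the allyl unit. Fallback: setting out from 12, alkylation of the slimmer and less basic sodium 2-methylbut-3-yn-2-olate (NaH, THF–DMF) gives the propargylic ether F4. Semihydrogenation of its terminal alkyne (H2, Pd/CaCO3 poisoned with Pb(OAc)2, quinoline) brings the route back at 15.

**Step 3.** The second coupling may stall, residual methylaluminium species may transfer methyl to the benzylic position or attack the ester, and the carboalumination of the silyl propargyl ether may be sluggish. Fallback: the polarity of the coupling is reversed. The alane 5 is quenched with iodine to give the vinyl iodide (E)-tert-butyl[(3-iodo-2-methylprop-2-en-1-yl)oxy]dimethylsilane F5. Setting out from 3, zinc insertion (Zn dust, LiCl, THF) gives methyl 3,5-bis[(bromozincio)methyl]-4-methoxybenzoate F6, an ester-tolerant benzylic zinc reagent. Negishi coupling of F6 with F5 under Pd(PPh3)4 brings the route back at 6.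

**Step 7.** Mono-desilylation is statistical; over-cleavage to the diol and incomplete conversion limit the throughput. Fallback: setting out from 10, excess TBAF gives the diol (2E,2'E)-4,4'-[2-methoxy-5-(OBO)-1,3-phenylene]bis(2-methylbut-2-en-1-ol) F7. Silylation of its monosodium alkoxide (NaH 1 equiv, then TBSCl 1 equiv, THF) brings the route back at 11.

## Further compounds

F1 | step 11 | (E)-4-{3-[(E)-4-(tert-butyldimethylsilyloxy)-3-methylbut-2-en-1-yl]-2-methoxy-5-(4-methyl-2,6,7-trioxabicyclo[2.2.2]octan-1-yl)phenyl}-2-methylbut-2-enal | CC12COC(c3cc(C/C=C(\C)C=O)c(OC)c(C/C=C(\C)CO[Si](C)(C)C(C)(C)C)c3)(OC1)OC2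
F2 | step 11 | (2E,4R)-1-{3-[(E)-4-(tert-butyldimethylsilyloxy)-3-methylbut-2-en-1-yl]-2-methoxy-5-(4-methyl-2,6,7-trioxabicyclo[2.2.2]octan-1-yl)phenyl}-3-methylhepta-2,6-dien-4-ol | CC12COC(c3cc(C/C=C(\C)[C@H](O)CC=C)c(OC)c(C/C=C(\C)CO[Si](C)(C)C(C)(C)C)c3)(OC1)OC2
F3 | step 11 | (2E,4R)-1-{3-[(E)-4-(tert-butyldimethylsilyloxy)-3-methylbut-2-en-1-yl]-2-methoxy-5-(4-methyl-2,6,7-trioxabicyclo[2.2.2]octan-1-yl)phenyl}-3,7-dimethylocta-2,6-dien-4-ol | CC12COC(c3cc(C/C=C(\C)[C@H](O)CC=C(C)C)c(OC)c(C/C=C(\C)CO[Si](C)(C)C(C)(C)C)c3)(OC1)OC2
F4 | step 9 | 1-{3-[(E)-4-(tert-butyldimethylsilyloxy)-3-methylbut-2-en-1-yl]-4-methoxy-5-[(E)-3-methyl-4-(2-methylbut-3-yn-2-yloxy)but-2-en-1-yl]phenyl}-4-methyl-2,6,7-trioxabicyclo[2.2.2]octane | CC12COC(c3cc(C/C=C(\C)COC(C)(C)C#C)c(OC)c(C/C=C(\C)CO[Si](C)(C)C(C)(C)C)c3)(OC1)OC2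
F5 | step 3 | (E)-tert-butyl[(3-iodo-2-methylprop-2-en-1-yl)oxy]dimethylsilane | I/C=C(\C)CO[Si](C)(C)C(C)(C)C
F6 | step 3 | methyl 3,5-bis[(bromozincio)methyl]-4-methoxybenzoate | COC(=O)c1cc(C[Zn]Br)c(OC)c(C[Zn]Br)c1
F7 | step 7 | (2E,2'E)-4,4'-[2-methoxy-5-(4-methyl-2,6,7-trioxabicyclo[2.2.2]octan-1-yl)-1,3-phenylene]bis(2-methylbut-2-en-1-ol) | CC12COC(c3cc(C/C=C(\C)CO)c(OC)c(C/C=C(\C)CO)c3)(OC1)OC2
A1 | alternative 1 | (2E,9E,11R)-1,11-bis(tert-butyldimethylsilyloxy)-2,10,14-trimethylpentadeca-2,9,13-trien-6-one | CC(C)(C)[Si](C)(C)OC/C(C)=C/CCC(=O)CC/C=C(\C)[C@H](O[Si](C)(C)C(C)(C)C)CC=C(C)C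
A2 | alternative 1 | 1,3-bis(dimethylamino)-2-(methoxycarbonyl)trimethinium hexafluorophosphate | COC(=O)C(C=[N+](C)C)=CN(C)C.F[P-](F)(F)(F)(F)F
A3 | alternative 1 | methyl 3-[(E)-4-(tert-butyldimethylsilyloxy)-3-methylbut-2-en-1-yl]-5-[(2E,4R)-4-(tert-butyldimethylsilyloxy)-3,7-dimethylocta-2,6-dien-1-yl]-4-hydroxybenzoate | COC(=O)c1cc(C/C=C(\C)CO[Si](C)(C)C(C)(C)C)c(O)c(C/C=C(\C)[C@H](O[Si](C)(C)C(C)(C)C)CC=C(C)C)c1
A4 | alternative 2 | 4-methylpent-3-en-1-yl N,N-diisopropylcarbamate | CC(C)=CCCOC(=O)N(C(C)C)C(C)C
A5 | alternative 2 | methyl 3-[(E)-4-(tert-butyldimethylsilyloxy)-3-methylbut-2-en-1-yl]-4-methoxy-5-[(Z)-3-(4,4,5,5-tetramethyl-1,3,2-dioxaborolan-2-yl)but-2-en-1-yl]benzoate | COC(=O)c1cc(C/C=C(\C)CO[Si](C)(C)C(C)(C)C)c(OC)c(C/C=C(\C)B2OC(C)(C)C(C)(C)O2)c1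
A6 | alternative 2 | methyl 3-[(E)-4-(tert-butyldimethylsilyloxy)-3-methylbut-2-en-1-yl]-5-[(2E,4R)-3,7-dimethyl-4-(4,4,5,5-tetramethyl-1,3,2-dioxaborolan-2-yl)octa-2,6-dien-1-yl]-4-methoxybenzoate | COC(=O)c1cc(C/C=C(\C)CO[Si](C)(C)C(C)(C)C)c(OC)c(C/C=C(\C)[C@H](B2OC(C)(C)C(C)(C)O2)CC=C(C)C)c1
A7 | alternative 3 | methyl 3-[(E)-4-(tert-butyldimethylsilyloxy)-3-methylbut-2-en-1-yl]-2-oxo-2H-pyran-5-carboxylate | COC(=O)C1=COC(=O)C(C/C=C(\C)CO[Si](C)(C)C(C)(C)C)=C1
A8 | alternative 3 | (4E,6R)-6-(tert-butyldimethylsilyloxy)-1-methoxy-5,9-dimethyldeca-4,8-dien-1-yne | COC#CC/C=C(\C)[C@H](O[Si](C)(C)C(C)(C)C)CC=C(C)C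
A9 | alternative 3 | methyl 3-[(E)-4-(tert-butyldimethylsilyloxy)-3-methylbut-2-en-1-yl]-5-[(2E,4R)-4-(tert-butyldimethylsilyloxy)-3,7-dimethylocta-2,6-dien-1-yl]-4-methoxybenzoate | COC(=O)c1cc(C/C=C(\C)CO[Si](C)(C)C(C)(C)C)c(OC)c(C/C=C(\C)[C@H](O[Si](C)(C)C(C)(C)C)CC=C(C)C)c1
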